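The numbers of this flask are assumed; what happens was integrated by code.

Millimoles per litre of solution are the currency of this flask, solids included:

    solid product ⇌ target, rate k1*(cs1 - [target]) while solid is left; crystals form when [target] > cs1 (cs1 = 7.1 mM, k1 = 0.0305 min⁻¹)
    dissolved substrate + partner → target (k2 = 0.0224 M⁻¹ min⁻¹)
    solid reagent ⇌ partner, rate k3*(cs3 - [partner]) while solid is left; crystals form when [partner] > cs3 (cs3 = 17 mM, k3 = 0.00107 min⁻¹)
    partner → decomposed reagent (k4 = 5.13 × 10⁻⁵ min⁻¹)
    solid substrate ⇌ dissolved substrate, rate k5*(cs5 - [dissolved substrate]) while solid is left; crystals form when [dissolved substrate] > cs5 (cs5 = 11 mM, k5 = 0.00231 min⁻¹)
    solid substrate + protic impurity → quenched substrate (k6 = 0.0428 M⁻¹ min⁻¹)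

solid substrate 0.020 M; protic impurity 6.00 mM; solid reagent 1.20 equiv; time 10 d

- amounts and yields of target count solid product too
- given per volume of solution although it is solid: solid substrate, solid product, solid reagent
- at the start none of the solid reagent is in solution
- at the start none of the solid substrate is in solution
- dissolved substrate means what is dissolved; the solid is not counted in it
- run time (flask): 10 d

1. how much target and solid product together there is at 10 d, in percent of the solid substrate charged
2. concentration of dissolved substrate in solution at 5.0 d, in percent of saturation
3. the change that raises the amount of target and solid product together at 10 d, in percent of the solid substrate charged most ("none" if none brings more than 2 percentage points) (elm / ash / larch / birch / none)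
4. amount of target and solid product together at 10 d, in percent of the solid substrate charged, after ash

- elm: doubling the solubility in step 5, all else as stated
- ash: doubling the dissolution coefficient of step 1, all else as stated
- larch: doubling the solubility in step 3, all else as stated
- birch: doubling the dissolution coefficient of step 5, all else as stated

1. Book the yield as the charge minus two corrections. For the quench, a first guess is the starting ratio of quench to dissolution, 20.2 %. But you should distrust it: that ratio belongs to the empty solution at the start, and it is no share of the run.

2. So use the impurity's own balance instead: the logarithm of its fall is k6 times the area under solid substrate against time. The part of the solid that fills the solution, up to the solubility of step 5, fades with time constant 1/k5 and gives an exposure of 0.204. The remaining solid leaves as step 2 drains the solution. With partner held at 13.3 mM by supply against its two losses, that drain is 0.00328 mM min⁻¹, and the triangle under this remainder gives 0.529.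

3. By this reckoning the impurity takes 15.6 % of the charge. Call this the quench toll: the share of charged solid substrate lost to protic impurity while solid lasts. It caps the yield at 84.4 %.

4. The second correction is the substrate still dissolved at the end. Solid lasts about 3180 min. Substrate is the limiting reagent at 1.20 equiv, and by then, taking the solid reagent as dissolved too, partner exceeds dissolved substrate by 4.95 mM; the toll enters this excess. A second-order tail starting from the solubility then leaves 6.14 % of the charge dissolved at the end, and 35.6 % of saturation at 5.0 d.

5. The yield comes to 78.3 %. Yet partner's half-life by decomposition, 9.4 d, is shorter than the run, so the excess keeps shrinking and I expect this figure to be high.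

6. Ash moves target between its two counted forms, so I keep 78.3 %. Ranking the changes by toll saved puts elm first, since its solubility exceeds the charge and the triangle vanishes.

The forecast gave 74.5 %, 35 %, elm and 74.5 %, holding that “step 1 merely moves target between solution and crystals”.

The flask gives 74.8 %, which is 3.5 percentage points below my figure, with 34.8 % of saturation at 5.0 d, and 74.8 % after ash. Elm gains 7.7 points, so elm is the change, ahead of birch at 1.6 points and larch at 1.4 points. Quenched substrate in the flask stands at 16.6 % at 10.0 d, against my toll of 15.6 %. In the neighbouring flask, with 3.00 equiv of solid reagent, the ceiling of 84.4 % stays above the yield: that flask reaches 82.3 %, with quenched substrate again at 16.6 % and 1.0 % of the charged solid substrate still there.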